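## Plan

- **Feature.** The benzene ring is numbered from the ester-bearing carbon (C1) through the two phenolic carbons (C2, C3). The ring edge C4–C5 then carries only hydrogen, so it can be made as a disubstituted alkene from two vinyl termini. C1–C3 are assembled beforehand as an open β-keto ester with an α'-silyloxy group.
- **Retrosynthetic cuts, in order.** The silyl group on O3; two ring hydrogens (arene back to cyclohexenone); C4=C5 (metathesis); C1–C6 (enolate allylation); C1–C2 (decarboxylative Claisen condensation); the alkyl ester C–O (alcoholysis of Meldrum's acid).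
- **Forward.** Monooctadecyl malonate and silylated vinylglycolic acid give the C1–C4 chain. Allyl bromide adds C6–C5. The only ring, a six-membered carbocycle, closes by metathesis and is then dehydrogenated and desilylated.
- **Stereochemistry.** The target has no stereocentre. The sp3 centres at C1 and C3 of the intermediates are uncontrolled and both become sp2 on aromatization.

Key step: step 6

Assumption: commercial methyl 2-hydroxybut-3-enoate is the racemate, so every sp3 centre on the way is racemic or an epimeric mixture, is written without a configuration descriptor in the SMILES, and vanishes on aromatization.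

## Route

Step 1
Reactants: 1 2,2-dimethyl-1,3-dioxane-4,6-dione (Meldrum's acid); 2 octadecan-1-ol
Product: 3 3-(octadecyloxy)-3-oxopropanoic acid (monooctadecyl malonate)
Conditions: toluene, 110 °C
Reagents that add atoms: none
Why: Thermal alcoholysis of Meldrum's acid, in which the primary alcohol opens the strongly activated cyclic acylal and acetone departs, is the standard way to monoalkyl malonates and stops at the half ester because the free acid formed is no longer an acylating agent.

Step 2
Reactants: 4 methyl 2-hydroxybut-3-enoate (racemic)
Product: 5 methyl 2-(tert-butyldimethylsilyloxy)but-3-enoate (racemic)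
Conditions: TBSCl, imidazole, CH2Cl2, 0 °C to rt
Reagents that add atoms: tert-butyldimethylsilyl chloride (TBSCl), CC(C)(C)[Si](C)(C)Cl
Why: Standard silylation of a secondary alcohol with TBSCl and imidazole, a base too weak to shift the vinyl group into conjugation with the ester; the stereocentre is untouched and racemic.

Step 3
Reactants: 5 methyl 2-(tert-butyldimethylsilyloxy)but-3-enoate
Product: 6 2-(tert-butyldimethylsilyloxy)but-3-enoic acid (racemic)
Conditions: LiOH, THF/H2O, 0 °C; then 1 M HCl to pH 3, 0 °C
Reagents that add atoms: lithium hydroxide, [Li+].[OH-]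
Why: Saponification of a methyl ester activated by its α-oxygen substituent is fast at 0 °C, the carboxylate formed resists further enolization so that the β,γ-alkene should stay in place, and a secondary TBS ether tolerates cold dilute hydroxide and a short acidification.

Step 4
Reactants: 6 2-(tert-butyldimethylsilyloxy)but-3-enoic acid; 3 3-(octadecyloxy)-3-oxopropanoic acid
Product: 9 octadecyl 4-(tert-butyldimethylsilyloxy)-3-oxohex-5-enoate (racemic), via acyl imidazolide 7 (not isolated), via magnesium malonate 8 (not isolated)
Conditions: 6, CDI, THF, rt; separately 3, Mg(OEt)2 (0.5 equiv), THF, rt, then evaporation; both combined in THF, rt; cold 0.5 M HCl work-up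
Reagents that add atoms: 1,1'-carbonyldiimidazole (CDI), O=C(n1ccnc1)n1ccnc1 (imidazolyl group of 7 only); Mg(OEt)2, CC[O-].CC[O-].[Mg+2] (magnesium of 8 only)
Why: Masamune–Brooks reaction (decarboxylative Claisen condensation): the magnesium-chelated malonate is C-acylated by the imidazolide under almost neutral conditions and then loses CO2, a protocol known to leave the α-centre of protected amino and hydroxy acids intact, which speaks for retention of the unconjugated vinyl group here.

Step 5
Reactants: 9 octadecyl 4-(tert-butyldimethylsilyloxy)-3-oxohex-5-enoate; 10 allyl bromide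
Product: 12 octadecyl 2-allyl-4-(tert-butyldimethylsilyloxy)-3-oxohex-5-enoate (racemic mixture of C2 epimers), via sodium enolate 11 (not isolated)
Conditions: NaH (1.0 equiv), THF, 0 °C; then 10 (1.05 equiv), 0 °C to rt
Reagents that add atoms: sodium hydride, [Na+].[H-] (sodium of 11 only)
Why: SN2 alkylation of a stabilized β-keto ester enolate with a soft allylic halide goes to carbon, and one equivalent of base places the only negative charge between the two carbonyls, which shields the γ-hydrogen beside the silyl ether and leaves no base once the halide is consumed; the new α-stereocentre is not controlled, equilibrates through the enol and is erased in step 7.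

Step 6
Reactants: 12 octadecyl 2-allyl-4-(tert-butyldimethylsilyloxy)-3-oxohex-5-enoate
Product: 13 octadecyl 3-(tert-butyldimethylsilyloxy)-2-oxocyclohex-4-ene-1-carboxylate (racemic mixture of C1 epimers)
Conditions: second-generation Grubbs catalyst (H2IMes)(PCy3)Cl2Ru=CHPh (5 mol %), 1,4-benzoquinone (10 mol %), CH2Cl2 (0.005 M), 40 °C; filtration through neutral alumina
Reagents that add atoms: none
Why: Ring-closing olefin metathesis by the carbene/metallacyclobutane cycle: after loss of PCy3 the ruthenium benzylidene exchanges with the less encumbered alkene, that of the allyl group (future C5), the resulting alkylidene adds across the vinyl group beside the silyl ether (future C4), and cycloreversion of the ruthenacyclobutane forms C4=C5 and a ruthenium methylidene that carries the chain, ethene being the only coproduct. The closest known reaction type is the closure of 1,7-octadienes bearing allylic silyl ethers or 1,3-dicarbonyl groups to cyclohexenes, including the metathesis–aromatization sequences that lead from acyclic dienyl ketones to phenols. The one ring formed is the six-membered carbocycle, closed between the two internal alkene carbons of the 1,7-diene as the terminal CH2 groups leave, without strain and with a necessarily cis endocyclic alkene. No stereocentre is created; the centres at C1 and C3 pass through as the epimeric mixture, the α-carbon equilibrates through the enol so that all material can cyclize, and both centres disappear in step 7. Two side reactions have to be held off, intermolecular metathesis and double-bond shift induced by ruthenium hydrides; high dilution together with the entropically easy six-ring closure of two terminal vinyl groups takes care of the former, and an acid- and base-free medium containing 1,4-benzoquinone as hydride scavenger takes care of the latter, which also spares the acidic allylic C3–H. Escape of ethene from the refluxing solution makes the closure irreversible.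

Step 7
Reactants: 13 octadecyl 3-(tert-butyldimethylsilyloxy)-2-oxocyclohex-4-ene-1-carboxylate
Product: 15 octadecyl 3-(tert-butyldimethylsilyloxy)-2-hydroxybenzoate, via enol tautomer 14 (not isolated)
Conditions: DDQ (1.1 equiv), toluene, 0 °C to rt; filtration from the precipitated hydroquinone
Reagents that add atoms: none
Why: DDQ dehydrogenation of a dihydroarene: the cyclic β-keto ester is largely enolized to the 1,4-cyclohexadiene 14, whose C6–H and C3–H are both doubly allylic, so hydride transfer from C6 gives a cation stabilized by the C2 hydroxyl and loss of the C3 proton completes the arene, while the neutral, non-polar medium from which the hydroquinone precipitates gives ionization of the allylic C3–O bond little chance, and any alkene-shifted or dienol tautomer of 13 has the same oxidation level and converges on 15.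

Step 8
Reactants: 15 octadecyl 3-(tert-butyldimethylsilyloxy)-2-hydroxybenzoate
Product: 16 octadecyl 2,3-dihydroxybenzoate (Gentiside E)
Conditions: Bu4NF (1.1 equiv), AcOH (1.2 equiv), THF, 0 °C
Reagents that add atoms: none
Why: Fluoride-induced cleavage of an aryl silyl ether is fast at 0 °C, and the acetic acid buffer protonates the phenoxide at once, so that the long-chain ester is not attacked and the catechol is not exposed to base and air.

## Compound list

1 | 2,2-dimethyl-1,3-dioxane-4,6-dione (Meldrum's acid) | CC1(C)OC(=O)CC(=O)O1 | starting material
2 | octadecan-1-ol | CCCCCCCCCCCCCCCCCCO | starting material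
3 | 3-(octadecyloxy)-3-oxopropanoic acid | CCCCCCCCCCCCCCCCCCOC(=O)CC(=O)O | intermediate
4 | methyl 2-hydroxybut-3-enoate (racemic) | COC(=O)C(O)C=C | starting material
5 | methyl 2-(tert-butyldimethylsilyloxy)but-3-enoate (racemic) | COC(=O)C(C=C)O[Si](C)(C)C(C)(C)C | intermediate
6 | 2-(tert-butyldimethylsilyloxy)but-3-enoic acid (racemic) | OC(=O)C(C=C)O[Si](C)(C)C(C)(C)C | intermediate
7 | 2-(tert-butyldimethylsilyloxy)-1-(imidazol-1-yl)but-3-en-1-one (racemic, not isolated) | O=C(C(C=C)O[Si](C)(C)C(C)(C)C)n1ccnc1 | intermediate
8 | magnesium bis[3-(octadecyloxy)-3-oxopropanoate] (not isolated) | [Mg+2].[O-]C(=O)CC(=O)OCCCCCCCCCCCCCCCCCC.[O-]C(=O)CC(=O)OCCCCCCCCCCCCCCCCCC | intermediate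
9 | octadecyl 4-(tert-butyldimethylsilyloxy)-3-oxohex-5-enoate (racemic) | CCCCCCCCCCCCCCCCCCOC(=O)CC(=O)C(C=C)O[Si](C)(C)C(C)(C)C | intermediate
10 | allyl bromide | C=CCBr | starting material
11 | sodium enolate of 9, drawn as the C2 carbanion (racemic, not isolated) | CCCCCCCCCCCCCCCCCCOC(=O)[CH-]C(=O)C(C=C)O[Si](C)(C)C(C)(C)C.[Na+] | intermediate
12 | octadecyl 2-allyl-4-(tert-butyldimethylsilyloxy)-3-oxohex-5-enoate (racemic, interconverting C2 epimers) | CCCCCCCCCCCCCCCCCCOC(=O)C(CC=C)C(=O)C(C=C)O[Si](C)(C)C(C)(C)C | intermediate
13 | octadecyl 3-(tert-butyldimethylsilyloxy)-2-oxocyclohex-4-ene-1-carboxylate (racemic, interconverting C1 epimers) | CCCCCCCCCCCCCCCCCCOC(=O)C1CC=CC(O[Si](C)(C)C(C)(C)C)C1=O | intermediate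
14 | octadecyl 3-(tert-butyldimethylsilyloxy)-2-hydroxycyclohexa-1,4-diene-1-carboxylate, enol tautomer of 13 (racemic, not isolated) | CCCCCCCCCCCCCCCCCCOC(=O)C1=C(O)C(O[Si](C)(C)C(C)(C)C)C=CC1 | intermediate
15 | octadecyl 3-(tert-butyldimethylsilyloxy)-2-hydroxybenzoate | CCCCCCCCCCCCCCCCCCOC(=O)c1cccc(O[Si](C)(C)C(C)(C)C)c1O | intermediate
16 | octadecyl 2,3-dihydroxybenzoate (Gentiside E) | CCCCCCCCCCCCCCCCCCOC(=O)c1cccc(O)c1O | target

## Step count and weak points

Total steps: 8. Longest linear sequence: 7 (steps 2 to 8, from 4); step 1 feeds the side branch.

**Step 7 (aromatization).**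
- What may go wrong: loss of silanol by 1,4-elimination across C3 and C6 may compete with hydride abstraction. It could be triggered by the acidic hydroquinone or by ionization of the allylic C3–O bond, and it would drop the ring to the monophenol oxidation level. Partial desilylation is a second way to lose material.
- Fallback, from 13 back to 15: dehydrogenation by selenoxide syn elimination, which fixes the site of unsaturation and never builds cationic character at C3. PhSeCl and pyridine in CH2Cl2 at 0 °C should selenenylate the enol at C1 to octadecyl 3-(tert-butyldimethylsilyloxy)-2-oxo-1-(phenylselanyl)cyclohex-4-ene-1-carboxylate F1. Aqueous H2O2 at 0 °C should oxidize it to octadecyl 3-(tert-butyldimethylsilyloxy)-2-oxo-1-(phenylseleninyl)cyclohex-4-ene-1-carboxylate F2. F2 eliminates towards C6–H and leaves octadecyl 5-(tert-butyldimethylsilyloxy)-6-oxocyclohexa-1,3-diene-1-carboxylate F3, the keto tautomer of 15, which should enolize at once.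

**Step 6 (ring closure).**
- What may go wrong: either terminal alkene may migrate into conjugation. The propagating carbene may be tied up by chelation to the 1,3-dicarbonyl unit, or intermolecular metathesis may erode the closure. The product may also lose silanol on acidic adsorbents.
- Fallback, from 12 back to 13: the same bond is closed one oxidation level lower, where there is no enolizable ketone and no acidic C3–H. NaBH4 in THF/MeOH at −20 °C should reduce the ketone to octadecyl 2-allyl-4-(tert-butyldimethylsilyloxy)-3-hydroxyhex-5-enoate F4 (diastereomer mixture). Metathesis with (H2IMes)(PCy3)Cl2Ru=CHPh in CH2Cl2 should give octadecyl 3-(tert-butyldimethylsilyloxy)-2-hydroxycyclohex-4-ene-1-carboxylate F5. Dess–Martin periodinane buffered with NaHCO3 should restore the ketone of 13.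

**Step 4 (acylation, together with the saponification before it).**
- What may go wrong: enolization of the ester or of the activated acyl derivative may slide the vinyl group into conjugation, and the branched α-silyloxy acyl donor may react sluggishly at carbon.
- Fallback, from 5 and 2 back to 9: an aldol addition and oxidation, which needs no activated acid.
  - iBu2AlH in CH2Cl2 at −78 °C should reduce 5 to 2-(tert-butyldimethylsilyloxy)but-3-enal F6, used crude.
  - Ac2O and pyridine convert 2 into octadecyl acetate F7, which LiN(iPr)2 in THF at −78 °C turns into lithium 1-(octadecyloxy)ethen-1-olate F8.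
  - Addition of F8 to F6 at −78 °C should give octadecyl 4-(tert-butyldimethylsilyloxy)-3-hydroxyhex-5-enoate F9 (diastereomer mixture), and Dess–Martin periodinane should oxidize it to 9.

## Further compounds

F1 | step 7 | octadecyl 3-(tert-butyldimethylsilyloxy)-2-oxo-1-(phenylselanyl)cyclohex-4-ene-1-carboxylate | CCCCCCCCCCCCCCCCCCOC(=O)C1([Se]c2ccccc2)CC=CC(O[Si](C)(C)C(C)(C)C)C1=O
F2 | step 7 | octadecyl 3-(tert-butyldimethylsilyloxy)-2-oxo-1-(phenylseleninyl)cyclohex-4-ene-1-carboxylate | CCCCCCCCCCCCCCCCCCOC(=O)C1([Se](=O)c2ccccc2)CC=CC(O[Si](C)(C)C(C)(C)C)C1=O
F3 | step 7 | octadecyl 5-(tert-butyldimethylsilyloxy)-6-oxocyclohexa-1,3-diene-1-carboxylate | CCCCCCCCCCCCCCCCCCOC(=O)C1=CC=CC(O[Si](C)(C)C(C)(C)C)C1=O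
F4 | step 6 | octadecyl 2-allyl-4-(tert-butyldimethylsilyloxy)-3-hydroxyhex-5-enoate | CCCCCCCCCCCCCCCCCCOC(=O)C(CC=C)C(O)C(C=C)O[Si](C)(C)C(C)(C)C
F5 | step 6 | octadecyl 3-(tert-butyldimethylsilyloxy)-2-hydroxycyclohex-4-ene-1-carboxylate | CCCCCCCCCCCCCCCCCCOC(=O)C1CC=CC(O[Si](C)(C)C(C)(C)C)C1O
F6 | step 4 | 2-(tert-butyldimethylsilyloxy)but-3-enal | O=CC(C=C)O[Si](C)(C)C(C)(C)C
F7 | step 4 | octadecyl acetate | CCCCCCCCCCCCCCCCCCOC(C)=O
F8 | step 4 | lithium 1-(octadecyloxy)ethen-1-olate | [Li+].C=C([O-])OCCCCCCCCCCCCCCCCCC
F9 | step 4 | octadecyl 4-(tert-butyldimethylsilyloxy)-3-hydroxyhex-5-enoate | CCCCCCCCCCCCCCCCCCOC(=O)CC(O)C(C=C)O[Si](C)(C)C(C)(C)C
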